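**Plan**

- Ansa numbering: amide carbonyl C1, diene C2–C5, tertiary carbinol C6, polyol C7–C14 (hydroxymethyl carbon C14'), enone C15–C17; C17 sits on naphthalene C5 and the nitrogen on naphthalene C2.
- The feature that carries the route is the (2Z,4E)-diene C2–C5 between C1 and C6. It is held as a 3-sulfolene whose α-carbons are C2 (methyl, C1 carbonyl) and C5 (H, C6), so the 23-membered ansa ring is stored as a 22-membered ring bridged by sulfur.
- Cuts, in retrosynthetic order: re-insertion of SO2 across C2/C5; C16–C17 (alkenyl iodide and aryl aldehyde); C5–C6 (sulfolene carbanion and methyl ketone); C1–C2 with C1–N (sulfolene carbanion and aryl isocyanate); then C14–C15, C13–C14, C7–C8 and C10–C11 in the chain and the second ring of the naphthalene.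
- Forward: chain C6–C16 from the Roche ester by two aldol reactions on pentan-3-one, an epoxide opening and an iodo-olefination; naphthalene by Stobbe benzannulation; fragment union at C5–C6; 22-membered ring at C16–C17; SO2 loss to the 23-membered ring; quinone and deprotection last.
- Stereochemistry: C12 from the Roche ester; C10/C11 from an anti aldol with Felkin–Anh control; C7/C8 from a syn aldol directed by C10; C9 by 1,3-anti reduction; C13/C14 by Sharpless epoxidation and invertive opening; C6 by Cram chelation; C15=C16 (Z) by Stork–Zhao olefination; C2=C3 (Z) and C4=C5 (E) from the cis sulfolene by disrotatory extrusion.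

Key step: step 30

Remark: amide 40 is racemic, so 41–44 are each a pair of diastereomers that differ only in the absolute sense of the two sulfolene carbons (2S,5S drawn, 2R,5R partner, both with the C2 methyl cis to C6, assuming the C5 facial selectivity claimed in step 27); the pair is carried on unseparated because both members give 45, and 43 is also a mixture of C17 epimers that step 29 removes.

**Chain fragment (steps 1–16)**

Step 1
Reactants: 1 methyl (R)-3-hydroxy-2-methylpropanoate
Product: 2 methyl (R)-3-[(tert-butyldiphenylsilyl)oxy]-2-methylpropanoate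
Conditions: t-BuPh2SiCl, imidazole, DMF, rt
Reagents that add atoms: tert-butyl(chloro)diphenylsilane CC(C)(C)[Si](Cl)(c1ccccc1)c1ccccc1
Why: Silylation of a primary alcohol under imidazole catalysis is routine and does not touch the stereocentre that becomes C12.

Step 2
Reactants: 2 methyl (R)-3-[(tert-butyldiphenylsilyl)oxy]-2-methylpropanoate
Product: 3 (R)-3-[(tert-butyldiphenylsilyl)oxy]-2-methylpropanal
Conditions: i-Bu2AlH, CH2Cl2, −78 °C; aq. potassium sodium tartrate
Reagents that add atoms: none
Why: Partial hydride reduction of the ester stops at the tetrahedral aluminate at −78 °C and should release the α-methyl aldehyde (C11) without epimerisation.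

Step 3
Reactants: 3 (R)-3-[(tert-butyldiphenylsilyl)oxy]-2-methylpropanal; 4 pentan-3-one
Product: 5 (4S,5S,6R)-7-[(tert-butyldiphenylsilyl)oxy]-5-hydroxy-4,6-dimethylheptan-3-one
Conditions: (c-Hex)2BCl, Et3N, Et2O, 0 °C; 3, −78 to −20 °C; H2O2, MeOH, pH 7 buffer
Reagents that add atoms: none
Why: Boron-mediated anti aldol reaction, in which the E enol borinate of 4 reacts through a chair transition state (C10/C11 anti) and attacks the aldehyde in the Felkin–Anh sense (C11/C12 syn).

Step 4
Reactants: 5 (4S,5S,6R)-7-[(tert-butyldiphenylsilyl)oxy]-5-hydroxy-4,6-dimethylheptan-3-one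
Product: 6 C11 triethylsilyl ether of 5
Conditions: Et3SiOTf, 2,6-lutidine, CH2Cl2, −78 °C
Reagents that add atoms: triethylsilyl trifluoromethanesulfonate CC[Si](CC)(CC)OS(=O)(=O)C(F)(F)F
Why: Silyl triflate silylation caps the β-hydroxyl so that the ethyl ketone can be enolised on its other side.

Step 5
Reactants: 6 C11 triethylsilyl ether of 5; 7 methacrolein
Product: 8 C6–C13 aldol adduct (C7 alcohol; C9 ketone; C6 as isopropenyl)
Conditions: TiCl4, i-Pr2NEt, CH2Cl2, −78 °C; then 7
Reagents that add atoms: none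
Why: Titanium-mediated syn aldol reaction, in which the Z chlorotitanium enolate gives the C7/C8 syn relationship through a chair transition state and the α-stereocentre C10 directs the aldehyde to the enolate face that makes the C8 and C10 methyl groups syn.

Step 6
Reactants: 8 C6–C13 aldol adduct
Product: 9 C7,C9 anti diol
Conditions: Me4NBH(OAc)3, MeCN/AcOH, −30 °C
Reagents that add atoms: none
Why: Evans–Saksena reduction, in which the C7 hydroxyl binds the acetoxyborohydride and delivers hydride intramolecularly to give the 1,3-anti diol and so fix C9.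

Step 7
Reactants: 9 C7,C9 anti diol
Product: 11 C9/C11 acetonide alcohol, via triol 10 (not isolated)
Conditions: PPTS (cat.), MeOH, rt; then Me2C(OMe)2, acetone, rt
Reagents that add atoms: 2,2-dimethoxypropane COC(C)(C)OC
Why: Acid methanolysis removes the triethylsilyl ether and equilibrating ketalisation should select the syn-1,3-diol C9/C11 (all-equatorial chair) over the anti-1,3-diol C7/C9, which leaves the C7 hydroxyl free.

Step 8
Reactants: 11 C9/C11 acetonide alcohol
Product: 12 C7 4-methoxybenzyl ether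
Conditions: NaH, 4-MeOC6H4CH2Cl, Bu4NI (cat.), DMF, 0 °C to rt
Reagents that add atoms: 4-methoxybenzyl chloride COc1ccc(CCl)cc1
Why: Williamson etherification installs at C7 the ether that later chelates magnesium and is removed oxidatively at the end.

Step 9
Reactants: 12 C7 4-methoxybenzyl ether
Product: 13 C13 primary alcohol
Conditions: Bu4NF, THF, rt
Reagents that add atoms: none
Why: Fluoride cleavage of the silyl ether frees only the C13 hydroxyl because the other oxygens are ethers or ketals.

Step 10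
Reactants: 13 C13 primary alcohol
Product: 15 ethyl (E)-enoate (C13=C14), via aldehyde 14 (not isolated)
Conditions: Dess–Martin periodinane, NaHCO3, CH2Cl2, rt; then Ph3P=CHCO2Et, rt
Reagents that add atoms: ethyl (triphenylphosphoranylidene)acetate CCOC(=O)C=P(c1ccccc1)(c1ccccc1)c1ccccc1
Why: Dess–Martin oxidation followed in the same flask by Wittig olefination with a stabilised ylide gives the E enoate and avoids isolating the epimerisable α-methyl aldehyde.

Step 11
Reactants: 15 ethyl (E)-enoate
Product: 16 (E)-allylic alcohol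
Conditions: i-Bu2AlH, CH2Cl2, −78 °C
Reagents that add atoms: none
Why: 1,2-Reduction of an enoate by the aluminium hydride gives the allylic alcohol needed for directed epoxidation.

Step 12
Reactants: 16 (E)-allylic alcohol
Product: 17 (13R,14R)-trans-epoxy alcohol
Conditions: Ti(Oi-Pr)4, D-(−)-diethyl tartrate, t-BuOOH, 4 Å MS, CH2Cl2, −20 °C
Reagents that add atoms: tert-butyl hydroperoxide CC(C)(C)OO
Why: Sharpless asymmetric epoxidation, in which the D-tartrate complex delivers oxygen to one face of the allylic alcohol under reagent control and sets C13, while the isopropenyl group has no free allylic hydroxyl and is left alone.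

Step 13
Reactants: 17 (13R,14R)-trans-epoxy alcohol
Product: 18 2-vinyl-1,3-diol (C13 and C14' hydroxyls; vinyl carbon C15)
Conditions: CH2=CHMgBr, CuI (10 mol%), THF/Et2O, −30 to 0 °C
Reagents that add atoms: vinylmagnesium bromide C=C[Mg]Br
Why: Copper-catalysed Grignard opening of a 2,3-epoxy alcohol by SN2 attack at C14, the epoxide carbon remote from the branched C12, proceeds with inversion and places the C13 oxygen and C14' syn.

Step 14
Reactants: 18 2-vinyl-1,3-diol
Product: 19 bis-acetonide diene
Conditions: Me2C(OMe)2, PPTS (cat.), CH2Cl2, rt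
Reagents that add atoms: 2,2-dimethoxypropane COC(C)(C)OC
Why: Ketalisation of the 1,3-diol gives a dioxane that holds the C13 chain and the C15 vinyl group trans-diequatorial.

Step 15
Reactants: 19 bis-acetonide diene
Product: 20 keto aldehyde (C6 methyl ketone; C15 aldehyde)
Conditions: OsO4 (2 mol%), NaIO4, 2,6-lutidine, dioxane/H2O, rt
Reagents that add atoms: sodium periodate [Na+].[O-]I(=O)(=O)=O; osmium tetroxide O=[Os](=O)(=O)=O
Why: Lemieux–Johnson cleavage converts both terminal alkenes in one operation, the isopropenyl group into the C6 methyl ketone and the vinyl group into the C15 aldehyde, and the lutidine buffer protects the C14 stereocentre.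

Step 16
Reactants: 20 keto aldehyde
Product: 21 chain fragment (C6 methyl ketone; (Z)-C15=C16 iodide)
Conditions: EtPPh3I, n-BuLi, THF; I2, −78 °C; NaN(SiMe3)2, −20 °C; then 20, −78 °C
Reagents that add atoms: ethyltriphenylphosphonium iodide CC[P+](c1ccccc1)(c1ccccc1)c1ccccc1.[I-]; iodine II
Why: Stork–Zhao olefination, in which the α-iodo ylide reacts at −78 °C with the aldehyde and not with the methyl ketone and gives the 2-iodoalkene with C14 cis to iodine (Z).

**Arene and sulfolene fragment (steps 17–26)**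

Step 17
Reactants: 22 4-hydroxy-3-methylbenzaldehyde
Product: 23 4-(benzyloxy)-3-methylbenzaldehyde
Conditions: BnBr, K2CO3, DMF, rt
Reagents that add atoms: benzyl bromide BrCc1ccccc1
Why: Williamson benzylation protects the phenol for the strongly basic condensation that follows.

Step 18
Reactants: 23 4-(benzyloxy)-3-methylbenzaldehyde; 24 dimethyl succinate
Product: 25 (E)-4-[4-(benzyloxy)-3-methylphenyl]-3-(methoxycarbonyl)but-3-enoic acid
Conditions: t-BuOK, t-BuOH, reflux; then aq. HCl
Reagents that add atoms: none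
Why: Stobbe condensation, in which the paraconate lactone intermediate opens to the half-ester with the aryl group cis to the CH2CO2H arm, as needed for ring closure.

Step 19
Reactants: 25 (E)-4-[4-(benzyloxy)-3-methylphenyl]-3-(methoxycarbonyl)but-3-enoic acid
Product: 27 methyl 6-(benzyloxy)-4-hydroxy-7-methyl-2-naphthoate, via aryl acetate 26 (not isolated)
Conditions: Ac2O, NaOAc, 140 °C; then K2CO3, MeOH, rt
Reagents that add atoms: none
Why: Friedel–Crafts cyclisation of the mixed anhydride should occur at the ring position para to the methyl group, because the other ortho position is flanked by that methyl, and methanolysis then frees the naphthol.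

Step 20
Reactants: 27 methyl 6-(benzyloxy)-4-hydroxy-7-methyl-2-naphthoate
Product: 30 methyl 6-(benzyloxy)-1,4-dimethoxy-7-methyl-2-naphthoate, via quinone 28 (not isolated), via hydroquinone 29 (not isolated)
Conditions: (KSO3)2NO, KH2PO4, acetone/H2O, rt; Na2S2O4, H2O/EtOAc; then Me2SO4, K2CO3, acetone, reflux
Reagents that add atoms: potassium nitrosodisulfonate [K+].[K+].[O-]S(=O)(=O)N([O])S(=O)(=O)[O-]; dimethyl sulfate COS(=O)(=O)OC
Why: Teuber oxidation of the naphthol at its free para position gives the 1,4-quinone, and dithionite reduction with O-methylation converts the reactive quinone ester directly into the robust dimethyl ether.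

Step 21
Reactants: 30 methyl 6-(benzyloxy)-1,4-dimethoxy-7-methyl-2-naphthoate
Product: 31 methyl 6-hydroxy-1,4-dimethoxy-7-methyl-2-naphthoate
Conditions: H2 (1 atm), Pd/C, EtOAc, rt
Reagents that add atoms: none
Why: Hydrogenolysis of the benzyl ether frees the naphthol that directs the formylation.

Step 22
Reactants: 31 methyl 6-hydroxy-1,4-dimethoxy-7-methyl-2-naphthoate
Product: 32 methyl 5-formyl-6-hydroxy-1,4-dimethoxy-7-methyl-2-naphthoate
Conditions: MgCl2, Et3N, (CH2O)n, MeCN, reflux
Reagents that add atoms: paraformaldehyde (formaldehyde unit) C=O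
Why: Casnati–Skattebøl ortho-formylation, in which the magnesium phenoxide delivers formaldehyde to the only free ortho position (naphthalene C5) and a second formaldehyde oxidises the benzylic alkoxide to the aldehyde that becomes C17.

Step 23
Reactants: 32 methyl 5-formyl-6-hydroxy-1,4-dimethoxy-7-methyl-2-naphthoate
Product: 33 methyl 5-formyl-1,4-dimethoxy-6-(methoxymethoxy)-7-methyl-2-naphthoate
Conditions: MeOCH2Cl, i-Pr2NEt, CH2Cl2, 0 °C to rt
Reagents that add atoms: chloromethyl methyl ether COCCl
Why: O-Alkylation of the acidic ortho-formyl phenol gives an acetal-type ether that survives carbanions and oxidants and is removed by mild acid at the end.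

Step 24
Reactants: 33 methyl 5-formyl-1,4-dimethoxy-6-(methoxymethoxy)-7-methyl-2-naphthoate
Product: 35 potassium 5-(dimethoxymethyl)-1,4-dimethoxy-6-(methoxymethoxy)-7-methyl-2-naphthoate, via acetal ester 34 (not isolated)
Conditions: HC(OMe)3, PPTS (cat.), MeOH, rt; evaporate; KOSiMe3, THF, rt
Reagents that add atoms: trimethyl orthoformate COC(OC)OC; potassium trimethylsilanolate C[Si](C)(C)[O-].[K+]
Why: Acetalisation masks the aldehyde against carbanions, and silanolate cleavage of the methyl ester gives the carboxylate under anhydrous, acid-free conditions that the labile acetal tolerates.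

Step 25
Reactants: 35 potassium 5-(dimethoxymethyl)-1,4-dimethoxy-6-(methoxymethoxy)-7-methyl-2-naphthoate; 36 3-sulfolene
Product: 39 racemic N-aryl 2,5-dihydrothiophene-2-carboxamide 1,1-dioxide, via acyl azide 37 (not isolated), via isocyanate 38 (not isolated)
Conditions: (PhO)2P(O)N3, toluene/DMF, rt then 85 °C; separately 36, n-BuLi, THF/DMPU, −100 °C, then the isocyanate solution; aq. NaHCO3
Reagents that add atoms: diphenylphosphoryl azide [N-]=[N+]=NP(=O)(Oc1ccccc1)Oc1ccccc1
Why: Curtius rearrangement gives the aryl isocyanate, and C-acylation of the α-sulfonyl carbanion of 3-sulfolene by that isocyanate forms the C1–C2 bond and the anilide in one operation.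

Step 26
Reactants: 39 racemic N-aryl 2,5-dihydrothiophene-2-carboxamide 1,1-dioxide
Product: 40 racemic N-aryl 2-methyl-2,5-dihydrothiophene-2-carboxamide 1,1-dioxide
Conditions: MeI, K2CO3, DMF, 0 °C to rt
Reagents that add atoms: iodomethane CI
Why: Alkylation of an active methine, in which carbonate removes the C2 proton flanked by sulfone, carboxamide and alkene and the delocalised anion is methylated at its α-carbon, so that any conjugated 2-sulfolene tautomer is funnelled into the same quaternary 3-sulfolene.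

**Union, ring closure and end game (steps 27–32)**

Step 27
Reactants: 40 racemic N-aryl 2-methyl-2,5-dihydrothiophene-2-carboxamide 1,1-dioxide; 21 chain fragment
Product: 42 seco aldehyde (sulfolene joined to C6; aryl aldehyde; alkenyl iodide), via acetal adduct 41 (not isolated)
Conditions: 40 (2 equiv), LiN(SiMe3)2 (4 equiv), THF, −100 °C; 21·MgBr2·OEt2, CH2Cl2/THF, −100 to −78 °C; AcOH; then 10% aq. citric acid, THF, 0 °C
Reagents that add atoms: water O
Why: Addition of a sulfonyl carbanion to a ketone, in which the N,C5-dilithiated sulfolene attacks the C6 carbonyl held in a magnesium chelate with the C7 ether anti to C8 (Cram chelate model, C6 and C7 oxygens syn), approach to the C5 face opposite the bulky N-lithio carboxanilide is expected to place C6 cis to the C2 methyl, and the mildly acidic work-up hydrolyses only the aryl dimethyl acetal.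

Step 28
Reactants: 42 seco aldehyde
Product: 43 macrocyclic C17 carbinol (22-membered; sulfolene-bridged)
Conditions: CrCl2 (15 equiv), NiCl2 (2 mol%), DMSO/THF, rt, 2 mM
Reagents that add atoms: none
Why: Nozaki–Hiyama–Kishi macrocyclisation, in which nickel-catalysed formation of the alkenyl species of trivalent chromium retains the Z geometry and its addition to the aryl aldehyde forms C16–C17 while tolerating the free hydroxyl, the anilide N–H and the sulfone.

Step 29
Reactants: 43 macrocyclic C17 carbinol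
Product: 44 macrocyclic sulfolene ketone
Conditions: Dess–Martin periodinane, NaHCO3, CH2Cl2, 0 °C to rt
Reagents that add atoms: none
Why: Dess–Martin oxidation of the allylic, benzylic alcohol gives the Z enone under buffered neutral conditions and merges the C17 epimers, the tertiary C6 hydroxyl being inert.

Step 30
Reactants: 44 macrocyclic sulfolene ketone
Product: 45 (2Z,4E)-dienamide macrocycle (23-membered)
Conditions: toluene (degassed), NaHCO3, BHT (cat.), 110 °C
Reagents that add atoms: none
Why: Thermal retro-cheletropic loss of SO2 from the 3-sulfolene is a concerted six-electron process in which both C–S bonds break while C2 and C5 rotate in a disrotatory sense, and the closest known reaction type is the stereospecific thermolysis of 2,5-disubstituted 3-sulfolenes to geometrically defined 1,3-dienes. No sigma bond is formed, so the 23-membered ansa ring arises by deletion of the one-atom sulfur bridge from the 22-membered ring, a ring expansion by extrusion and not a ring-closing event. No stereocentre is created; the new stereogenic elements are the C2=C3 and C4=C5 geometries, and both are dictated by the cis relationship of the C2 methyl and C6 on the sulfolene. The step needs outward rotation of the methyl group and of C6 with inward rotation of the C1 carbonyl and the C5 hydrogen, which gives 2Z,4E, and the opposite disrotation would push the quaternary C6 and the methyl group into the interior of the diene and should be sterically excluded. Both members of the diastereomer pair have this relative configuration and therefore give the same product, and solid NaHCO3 takes up SO2 and acid traces so that the enone and the tertiary dienyl carbinol should not isomerise.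

Step 31
Reactants: 45 (2Z,4E)-dienamide macrocycle
Product: 46 amidoquinone with free C6 and C7 hydroxyls
Conditions: (NH4)2Ce(NO3)6, MeCN/H2O, 0 °C
Reagents that add atoms: water O
Why: Oxidative demethylation of the 2-amido-1,4-dimethoxynaphthalene by tetravalent cerium gives the para-quinone, and the same oxidant cleaves the 4-methoxybenzyl ether at C7 by benzylic oxidation.

Step 32
Reactants: 46 amidoquinone
Product: 47 CNP0297124.1
Conditions: 2 M HCl (aq), THF/MeOH, rt
Reagents that add atoms: none
Why: Acid-catalysed hydrolysis of the two acetonides and of the aryl methoxymethyl ether completes the target, and ionisation at C6 should be slow because the adjacent diene is conjugated to the amide carbonyl.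

**Compound list**

1 | methyl (R)-3-hydroxy-2-methylpropanoate | COC(=O)[C@H](C)CO | starting material
2 | methyl (R)-3-[(tert-butyldiphenylsilyl)oxy]-2-methylpropanoate | COC(=O)[C@H](C)CO[Si](c1ccccc1)(c1ccccc1)C(C)(C)C | intermediate
3 | (R)-3-[(tert-butyldiphenylsilyl)oxy]-2-methylpropanal (C11–C13) | O=C[C@H](C)CO[Si](c1ccccc1)(c1ccccc1)C(C)(C)C | intermediate
4 | pentan-3-one | CCC(=O)CC | starting material
5 | (4S,5S,6R)-7-[(tert-butyldiphenylsilyl)oxy]-5-hydroxy-4,6-dimethylheptan-3-one (C8–C13; 10,11-anti; 11,12-syn) | CCC(=O)[C@@H](C)[C@@H](O)[C@H](C)CO[Si](c1ccccc1)(c1ccccc1)C(C)(C)C | intermediate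
6 | C11 triethylsilyl ether of 5 | CCC(=O)[C@@H](C)[C@@H](O[Si](CC)(CC)CC)[C@H](C)CO[Si](c1ccccc1)(c1ccccc1)C(C)(C)C | intermediate
7 | methacrolein (2-methylprop-2-enal) | CC(=C)C=O | starting material
8 | C6–C13 aldol adduct: C7 alcohol, C9 ketone, C6 as isopropenyl (7,8-syn; 8,10-syn) | C=C(C)[C@H](O)[C@@H](C)C(=O)[C@@H](C)[C@@H](O[Si](CC)(CC)CC)[C@H](C)CO[Si](c1ccccc1)(c1ccccc1)C(C)(C)C | intermediate
9 | C7,C9 anti diol (C11 triethylsilyl ether) | C=C(C)[C@H](O)[C@@H](C)[C@@H](O)[C@@H](C)[C@@H](O[Si](CC)(CC)CC)[C@H](C)CO[Si](c1ccccc1)(c1ccccc1)C(C)(C)C | intermediate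
10 | C7,C9,C11 triol | C=C(C)[C@H](O)[C@@H](C)[C@@H](O)[C@@H](C)[C@@H](O)[C@H](C)CO[Si](c1ccccc1)(c1ccccc1)C(C)(C)C | intermediate
11 | C9/C11 acetonide with free C7 hydroxyl | C=C(C)[C@H](O)[C@@H](C)[C@@H](OC5(C)C)[C@@H](C)[C@@H](O5)[C@H](C)CO[Si](c1ccccc1)(c1ccccc1)C(C)(C)C | intermediate
12 | C7 4-methoxybenzyl ether, C13 silyl ether | C=C(C)[C@H](OCc1ccc(OC)cc1)[C@@H](C)[C@@H](OC5(C)C)[C@@H](C)[C@@H](O5)[C@H](C)CO[Si](c1ccccc1)(c1ccccc1)C(C)(C)C | intermediate
13 | C13 primary alcohol | C=C(C)[C@H](OCc1ccc(OC)cc1)[C@@H](C)[C@@H](OC5(C)C)[C@@H](C)[C@@H](O5)[C@H](C)CO | intermediate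
14 | C13 aldehyde | C=C(C)[C@H](OCc1ccc(OC)cc1)[C@@H](C)[C@@H](OC5(C)C)[C@@H](C)[C@@H](O5)[C@H](C)C=O | intermediate
15 | ethyl (E)-enoate (C13=C14; ester carbon C14') | C=C(C)[C@H](OCc1ccc(OC)cc1)[C@@H](C)[C@@H](OC5(C)C)[C@@H](C)[C@@H](O5)[C@H](C)/C=C/C(=O)OCC | intermediate
16 | (E)-allylic alcohol | C=C(C)[C@H](OCc1ccc(OC)cc1)[C@@H](C)[C@@H](OC5(C)C)[C@@H](C)[C@@H](O5)[C@H](C)/C=C/CO | intermediate
17 | (13R,14R)-trans-epoxy alcohol | C=C(C)[C@H](OCc1ccc(OC)cc1)[C@@H](C)[C@@H](OC5(C)C)[C@@H](C)[C@@H](O5)[C@H](C)[C@@H](O1)[C@H]1CO | intermediate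
18 | 2-vinyl-1,3-diol (C13 and C14' hydroxyls; vinyl carbon C15) | C=C(C)[C@H](OCc1ccc(OC)cc1)[C@@H](C)[C@@H](OC5(C)C)[C@@H](C)[C@@H](O5)[C@H](C)[C@@H](O)[C@H](CO)C=C | intermediate
19 | bis-acetonide diene (C9/C11 and C13/C14' acetonides) | C=C(C)[C@H](OCc1ccc(OC)cc1)[C@@H](C)[C@@H](OC5(C)C)[C@@H](C)[C@@H](O5)[C@H](C)[C@@H](OC6(C)C)[C@H](CO6)C=C | intermediate
20 | keto aldehyde (C6 methyl ketone, C15 aldehyde) | CC(=O)[C@H](OCc1ccc(OC)cc1)[C@@H](C)[C@@H](OC5(C)C)[C@@H](C)[C@@H](O5)[C@H](C)[C@@H](OC6(C)C)[C@H](CO6)C=O | intermediate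
21 | chain fragment: C6 methyl ketone, (Z)-C15=C16 iodide | CC(=O)[C@H](OCc1ccc(OC)cc1)[C@@H](C)[C@@H](OC5(C)C)[C@@H](C)[C@@H](O5)[C@H](C)[C@@H](OC6(C)C)[C@H](CO6)/C=C(/C)I | intermediate
22 | 4-hydroxy-3-methylbenzaldehyde | Cc1cc(C=O)ccc1O | starting material
23 | 4-(benzyloxy)-3-methylbenzaldehyde | Cc1cc(C=O)ccc1OCc1ccccc1 | intermediate
24 | dimethyl succinate | COC(=O)CCC(=O)OC | starting material
25 | (E)-4-[4-(benzyloxy)-3-methylphenyl]-3-(methoxycarbonyl)but-3-enoic acid | COC(=O)/C(CC(=O)O)=C/c1ccc(OCc2ccccc2)c(C)c1 | intermediate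
26 | methyl 4-acetoxy-6-(benzyloxy)-7-methyl-2-naphthoate | COC(=O)c1cc(OC(C)=O)c2cc(OCc3ccccc3)c(C)cc2c1 | intermediate
27 | methyl 6-(benzyloxy)-4-hydroxy-7-methyl-2-naphthoate | COC(=O)c1cc(O)c2cc(OCc3ccccc3)c(C)cc2c1 | intermediate
28 | methyl 6-(benzyloxy)-7-methyl-1,4-dioxo-1,4-dihydronaphthalene-2-carboxylate | COC(=O)C1=CC(=O)c2cc(OCc3ccccc3)c(C)cc2C1=O | intermediate
29 | methyl 6-(benzyloxy)-1,4-dihydroxy-7-methyl-2-naphthoate | COC(=O)c1cc(O)c2cc(OCc3ccccc3)c(C)cc2c1O | intermediate
30 | methyl 6-(benzyloxy)-1,4-dimethoxy-7-methyl-2-naphthoate | COC(=O)c1cc(OC)c2cc(OCc3ccccc3)c(C)cc2c1OC | intermediate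
31 | methyl 6-hydroxy-1,4-dimethoxy-7-methyl-2-naphthoate | COC(=O)c1cc(OC)c2cc(O)c(C)cc2c1OC | intermediate
32 | methyl 5-formyl-6-hydroxy-1,4-dimethoxy-7-methyl-2-naphthoate | COC(=O)c1cc(OC)c2c(C=O)c(O)c(C)cc2c1OC | intermediate
33 | methyl 5-formyl-1,4-dimethoxy-6-(methoxymethoxy)-7-methyl-2-naphthoate | COC(=O)c1cc(OC)c2c(C=O)c(OCOC)c(C)cc2c1OC | intermediate
34 | methyl 5-(dimethoxymethyl)-1,4-dimethoxy-6-(methoxymethoxy)-7-methyl-2-naphthoate | COC(=O)c1cc(OC)c2c(C(OC)OC)c(OCOC)c(C)cc2c1OC | intermediate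
35 | potassium 5-(dimethoxymethyl)-1,4-dimethoxy-6-(methoxymethoxy)-7-methyl-2-naphthoate | [K+].[O-]C(=O)c1cc(OC)c2c(C(OC)OC)c(OCOC)c(C)cc2c1OC | intermediate
36 | 3-sulfolene (2,5-dihydrothiophene 1,1-dioxide) | O=S1(=O)CC=CC1 | starting material
37 | 5-(dimethoxymethyl)-1,4-dimethoxy-6-(methoxymethoxy)-7-methyl-2-naphthoyl azide | [N-]=[N+]=NC(=O)c1cc(OC)c2c(C(OC)OC)c(OCOC)c(C)cc2c1OC | intermediate
38 | 5-(dimethoxymethyl)-2-isocyanato-1,4-dimethoxy-6-(methoxymethoxy)-7-methylnaphthalene | O=C=Nc1cc(OC)c2c(C(OC)OC)c(OCOC)c(C)cc2c1OC | intermediate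
39 | racemic N-[5-(dimethoxymethyl)-1,4-dimethoxy-6-(methoxymethoxy)-7-methylnaphthalen-2-yl]-2,5-dihydrothiophene-2-carboxamide 1,1-dioxide | O=C(Nc1cc(OC)c2c(C(OC)OC)c(OCOC)c(C)cc2c1OC)C1C=CCS1(=O)=O | intermediate
40 | racemic N-[5-(dimethoxymethyl)-1,4-dimethoxy-6-(methoxymethoxy)-7-methylnaphthalen-2-yl]-2-methyl-2,5-dihydrothiophene-2-carboxamide 1,1-dioxide | CC1(C(=O)Nc2cc(OC)c3c(C(OC)OC)c(OCOC)c(C)cc3c2OC)C=CCS1(=O)=O | intermediate
41 | union product with aryl dimethyl acetal ((2S,5S) member of the pair; C2 methyl cis to C6; free C6 hydroxyl) | C[C@@]7(C(=O)Nc1cc(OC)c2c(C(OC)OC)c(OCOC)c(C)cc2c1OC)C=C[C@H](S7(=O)=O)[C@@](C)(O)[C@H](OCc1ccc(OC)cc1)[C@@H](C)[C@@H](OC5(C)C)[C@@H](C)[C@@H](O5)[C@H](C)[C@@H](OC6(C)C)[C@H](CO6)/C=C(/C)I | intermediate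
42 | seco aldehyde ((2S,5S) member of the pair) | C[C@@]7(C(=O)Nc1cc(OC)c2c(C=O)c(OCOC)c(C)cc2c1OC)C=C[C@H](S7(=O)=O)[C@@](C)(O)[C@H](OCc1ccc(OC)cc1)[C@@H](C)[C@@H](OC5(C)C)[C@@H](C)[C@@H](O5)[C@H](C)[C@@H](OC6(C)C)[C@H](CO6)/C=C(/C)I | intermediate
43 | macrocyclic C17 carbinol, 22-membered and sulfolene-bridged ((2S,5S) member of the pair; both C17 epimers) | C[C@]17C=C[C@H](S7(=O)=O)[C@@](C)(O)[C@H](OCc8ccc(OC)cc8)[C@@H](C)[C@@H](OC5(C)C)[C@@H](C)[C@@H](O5)[C@H](C)[C@@H](OC6(C)C)[C@H](CO6)/C=C(/C)C(O)c2c(OCOC)c(C)cc3c2c(OC)cc(NC1=O)c3OC | intermediate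
44 | macrocyclic sulfolene ketone, precursor of the key step ((2S,5S) member of the pair) | C[C@]17C=C[C@H](S7(=O)=O)[C@@](C)(O)[C@H](OCc8ccc(OC)cc8)[C@@H](C)[C@@H](OC5(C)C)[C@@H](C)[C@@H](O5)[C@H](C)[C@@H](OC6(C)C)[C@H](CO6)/C=C(/C)C(=O)c2c(OCOC)c(C)cc3c2c(OC)cc(NC1=O)c3OC | intermediate
45 | protected (2Z,4E)-dienamide macrocycle, 23-membered | C/C1=C/C=C/[C@@](C)(O)[C@H](OCc8ccc(OC)cc8)[C@@H](C)[C@@H](OC5(C)C)[C@@H](C)[C@@H](O5)[C@H](C)[C@@H](OC6(C)C)[C@H](CO6)/C=C(/C)C(=O)c2c(OCOC)c(C)cc3c2c(OC)cc(NC1=O)c3OC | intermediate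
46 | amidoquinone with two acetonides and the aryl methoxymethyl ether | C/C1=C/C=C/[C@@](C)(O)[C@H](O)[C@@H](C)[C@@H](OC5(C)C)[C@@H](C)[C@@H](O5)[C@H](C)[C@@H](OC6(C)C)[C@H](CO6)/C=C(/C)C(=O)c2c(OCOC)c(C)cc3c2C(=O)C=C(NC1=O)C3=O | intermediate
47 | CNP0297124.1 | C/C1=C/C=C/[C@@](C)(O)[C@H](O)[C@@H](C)[C@@H](O)[C@@H](C)[C@@H](O)[C@H](C)[C@@H](O)[C@H](CO)/C=C(/C)C(=O)c2c(O)c(C)cc3c2C(=O)C=C(NC1=O)C3=O | target

**Step count and risks**

Total steps: 32. Longest linear sequence: 22 steps (steps 1–16 and 27–32, from 1 to 47).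

Steps most likely to fail:

1. Step 27 (fragment union). What may go wrong: proton transfer from the methyl ketone to the dianion instead of addition, fragmentation of the lithiated sulfolene to a dienyl sulfinate if the temperature rises, reversal of the addition before the quench, and too small a facial bias at C5 between the methyl face and the carboxanilide face. Fallback: set out from ketone 21 and build the quaternary C2 only after the C5–C6 bond exists. Lithiated 3-sulfolene (from 36, n-BuLi, −100 °C, in excess) is added to the MgBr2 chelate of 21 to give the 2-(hydroxyalkyl)sulfolene F1. The tertiary hydroxyl is capped with Me3SiOTf and 2,6-lutidine to give the silyl ether F2. LiN(SiMe3)2 with MeI present at −78 °C methylates the unhindered ring CH2 to give the 2-methyl sulfolene F3. A second deprotonation at the same carbon (n-BuLi, −100 °C) and trapping with isocyanate 38, generated from 35 as in step 25, puts the carboxanilide trans to the large C5 substituent, that is with the methyl cis to C6, and gives the amide F4. The citric acid work-up of step 27 then removes the trimethylsilyl group and the dimethyl acetal, and the route is rejoined at 42.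

2. Step 28 (ring closure). What may go wrong: slow addition of the alkenylchromium species to an aldehyde flanked by the methoxymethyl ether and the peri methoxy group, so that protonation of the organometallic and intermolecular coupling outrun cyclisation. Fallback: set out from amide 40 and ketone 21, form C16–C17 between the free fragments and close the ring at C5–C6 instead. Citric acid hydrolysis of 40 gives the aldehyde F5. Intermolecular CrCl2/NiCl2 coupling of F5 with 21, whose methyl ketone is inert, gives the acyclic carbinol F6, which is silylated with Et3SiOTf to the triethylsilyl ether F7. LiN(SiMe3)2 with MgBr2·OEt2 at high dilution and −78 °C then closes the 22-membered ring by chelation-controlled addition of the C5 carbanion to the C6 ketone and gives the macrocyclic silyl ether F8. HF·pyridine removes the silyl group, and the route is rejoined at 43.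

3. Step 30 (key step). What may go wrong: migration of the ring double bond into conjugation with the sulfone, which would block the extrusion, thermal Z to E isomerisation of the C15=C16 enone during heating, and retro-aldol cleavage of the β-hydroxy sulfone. Fallback: keep the macrocyclic cheletropic step but run it one stage earlier, setting out from carbinol 43, which carries no enone. Heating 43 in toluene with NaHCO3 gives the dienamide carbinol F9, and Dess–Martin oxidation of its C17 alcohol rejoins the route at 45.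

Further compounds
F1 | step 27 | 2-(hydroxyalkyl)-3-sulfolene from 21 (C6 carbinol; both C5 epimers) | O=S1(=O)CC=CC1[C@@](C)(O)[C@H](OCc1ccc(OC)cc1)[C@@H](C)[C@@H](OC5(C)C)[C@@H](C)[C@@H](O5)[C@H](C)[C@@H](OC6(C)C)[C@H](CO6)/C=C(/C)I
F2 | step 27 | C6 trimethylsilyl ether of F1 | O=S1(=O)CC=CC1[C@@](C)(O[Si](C)(C)C)[C@H](OCc1ccc(OC)cc1)[C@@H](C)[C@@H](OC5(C)C)[C@@H](C)[C@@H](O5)[C@H](C)[C@@H](OC6(C)C)[C@H](CO6)/C=C(/C)I
F3 | step 27 | 2-methyl-5-substituted 3-sulfolene | CC1C=CC(S1(=O)=O)[C@@](C)(O[Si](C)(C)C)[C@H](OCc1ccc(OC)cc1)[C@@H](C)[C@@H](OC5(C)C)[C@@H](C)[C@@H](O5)[C@H](C)[C@@H](OC6(C)C)[C@H](CO6)/C=C(/C)I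
F4 | step 27 | silylated union product with aryl dimethyl acetal ((2S,5S) member) | C[C@@]7(C(=O)Nc1cc(OC)c2c(C(OC)OC)c(OCOC)c(C)cc2c1OC)C=C[C@H](S7(=O)=O)[C@@](C)(O[Si](C)(C)C)[C@H](OCc1ccc(OC)cc1)[C@@H](C)[C@@H](OC5(C)C)[C@@H](C)[C@@H](O5)[C@H](C)[C@@H](OC6(C)C)[C@H](CO6)/C=C(/C)I
F5 | step 28 | racemic N-[5-formyl-1,4-dimethoxy-6-(methoxymethoxy)-7-methylnaphthalen-2-yl]-2-methyl-2,5-dihydrothiophene-2-carboxamide 1,1-dioxide | CC1(C(=O)Nc2cc(OC)c3c(C=O)c(OCOC)c(C)cc3c2OC)C=CCS1(=O)=O
F6 | step 28 | acyclic C17 carbinol with C6 methyl ketone | CC(=O)[C@H](OCc1ccc(OC)cc1)[C@@H](C)[C@@H](OC5(C)C)[C@@H](C)[C@@H](O5)[C@H](C)[C@@H](OC6(C)C)[C@H](CO6)/C=C(/C)C(O)c1c(OCOC)c(C)cc2c1c(OC)cc(NC(=O)C1(C)C=CCS1(=O)=O)c2OC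
F7 | step 28 | C17 triethylsilyl ether of F6 | CC(=O)[C@H](OCc1ccc(OC)cc1)[C@@H](C)[C@@H](OC5(C)C)[C@@H](C)[C@@H](O5)[C@H](C)[C@@H](OC6(C)C)[C@H](CO6)/C=C(/C)C(O[Si](CC)(CC)CC)c1c(OCOC)c(C)cc2c1c(OC)cc(NC(=O)C1(C)C=CCS1(=O)=O)c2OC
F8 | step 28 | macrocyclic C17 triethylsilyl ether, sulfolene-bridged ((2S,5S) member) | C[C@]17C=C[C@H](S7(=O)=O)[C@@](C)(O)[C@H](OCc8ccc(OC)cc8)[C@@H](C)[C@@H](OC5(C)C)[C@@H](C)[C@@H](O5)[C@H](C)[C@@H](OC6(C)C)[C@H](CO6)/C=C(/C)C(O[Si](CC)(CC)CC)c2c(OCOC)c(C)cc3c2c(OC)cc(NC1=O)c3OC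
F9 | step 30 | (2Z,4E)-dienamide macrocycle with C17 carbinol | C/C1=C/C=C/[C@@](C)(O)[C@H](OCc8ccc(OC)cc8)[C@@H](C)[C@@H](OC5(C)C)[C@@H](C)[C@@H](O5)[C@H](C)[C@@H](OC6(C)C)[C@H](CO6)/C=C(/C)C(O)c2c(OCOC)c(C)cc3c2c(OC)cc(NC1=O)c3OC
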